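**Plan**
Cuts: the quinone goes back to a dibenzyl hydroquinone and the 6-OMe to a phenol. O1–C8a and C4–C4a of the chroman are then cut in one operation. Last, C3–C4 is cut between a ring A benzylic bromide and a ring B arylacetyl imide.
Enabling feature: on ring A, O1 (at C8a) lies para to the C6 oxygen, C4 sits on C4a beside C8a, and C8 on the other flank carries oxygen. A 4-alkylphenol shows this pattern after its own side-chain alcohol has dearomatised it and the side-chain carbon has moved to the free neighbouring ring carbon.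
Forward order: rings A and B start as purchased arenes and are joined through C3–C4. The heterocycle forms last, first as a spiro tetrahydrofuran on a cyclohexadienone, then enlarged to the dihydropyran as ring A regains aromaticity. The quinone is unveiled at the end.
Stereochemistry: the only stereocentre, C3 (S), is set by alkylating the sodium enolate of an (S)-4-benzyl-2-oxazolidinone imide and is a spectator afterwards.

Key step: step 14

Assumption: C3 of the target SMILES is read as S; 2,4-dihydroxy-3-methoxybenzaldehyde, 2,3-dimethoxyphenol, (S)-4-benzyl-2-oxazolidinone and BrZnCH2CO2Et in THF are taken as catalogue items.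

**Route**

Step 1
Reactants: 1 2,4-dihydroxy-3-methoxybenzaldehyde
Product: 2 4-formyl-3-hydroxy-2-methoxyphenyl 4-methylbenzenesulfonate
Conditions: TsCl (1.0 equiv), K2CO3, acetone, 0 °C to rt
Reagents that add atoms: 4-toluenesulfonyl chloride, Cc1ccc(cc1)S(=O)(=O)Cl
Why: The 2-hydroxyl is hydrogen-bonded to the formyl oxygen, so base-mediated O-sulfonylation should take the free, more acidic 4-hydroxyl, and the electron-poor sulfonate later tempers the benzylic bromide.

Step 2
Reactants: 2 4-formyl-3-hydroxy-2-methoxyphenyl 4-methylbenzenesulfonate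
Product: 3 3-(benzyloxy)-4-formyl-2-methoxyphenyl 4-methylbenzenesulfonate
Conditions: BnBr, K2CO3, DMF, 60 °C
Reagents that add atoms: benzyl bromide, BrCc1ccccc1
Why: Williamson etherification of the remaining chelated phenol needs only warm carbonate in DMF, which an aryl tosylate tolerates.

Step 3
Reactants: 3 3-(benzyloxy)-4-formyl-2-methoxyphenyl 4-methylbenzenesulfonate
Product: 4 3-(benzyloxy)-4-(hydroxymethyl)-2-methoxyphenyl 4-methylbenzenesulfonate
Conditions: NaBH4, THF/MeOH, 0 °C
Reagents that add atoms: none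
Why: Borohydride reduction of an aromatic aldehyde is fast at 0 °C and leaves the sulfonate and the ethers untouched.

Step 4
Reactants: 4 3-(benzyloxy)-4-(hydroxymethyl)-2-methoxyphenyl 4-methylbenzenesulfonate
Product: 5 3-(benzyloxy)-4-(bromomethyl)-2-methoxyphenyl 4-methylbenzenesulfonate
Conditions: PBr3 (0.4 equiv), CH2Cl2, 0 °C
Reagents that add atoms: phosphorus tribromide, BrP(Br)Br
Why: PBr3 converts a benzylic alcohol through a phosphite ester and SN2 displacement by bromide, and the para sulfonate should suppress ionisation enough for the bromide to be handled.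

Step 5
Reactants: 6 2,3-dimethoxyphenol
Product: 7 2,3-dimethoxy-1,4-benzoquinone
Conditions: (KSO3)2NO (2.2 equiv), KH2PO4 buffer, H2O/acetone, rt
Reagents that add atoms: potassium nitrosodisulfonate, [K+].[K+].[O]N(S([O-])(=O)=O)S([O-])(=O)=O
Why: In the Teuber oxidation one nitroxyl radical removes the phenolic hydrogen and a second delivers oxygen to the free para position, which should give the para-quinone.

Step 6
Reactants: 7 2,3-dimethoxy-1,4-benzoquinone
Product: 9 1,4-bis(benzyloxy)-2,3-dimethoxybenzene, via 2,3-dimethoxyhydroquinone 8 (not isolated)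
Conditions: Na2S2O4, THF/H2O, rt; extract under N2; BnBr, K2CO3, DMF, 60 °C
Reagents that add atoms: benzyl bromide, BrCc1ccccc1
Why: Dithionite reduction followed by double Williamson benzylation is the standard reductive alkylation of a quinone, and the symmetric product makes the next substitution regiochemically unambiguous.

Step 7
Reactants: 9 1,4-bis(benzyloxy)-2,3-dimethoxybenzene
Product: 10 1,4-bis(benzyloxy)-5-bromo-2,3-dimethoxybenzene
Conditions: NBS (1.0 equiv), MeCN, 0 °C to rt
Reagents that add atoms: N-bromosuccinimide, O=C1CCC(=O)N1Br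
Why: In this electrophilic aromatic bromination the two free ring positions are equivalent, and the first bromine should slow a second substitution.

Step 8
Reactants: 10 1,4-bis(benzyloxy)-5-bromo-2,3-dimethoxybenzene
Product: 11 ethyl 2-[2,5-bis(benzyloxy)-3,4-dimethoxyphenyl]acetate
Conditions: BrZnCH2CO2Et, Pd2(dba)3 (cat.), XPhos (cat.), THF, 65 °C
Reagents that add atoms: (2-ethoxy-2-oxoethyl)zinc bromide, CCOC(=O)C[Zn]Br
Why: This is a Negishi-type coupling of a Reformatsky reagent, in which zerovalent palladium with a bulky biaryl phosphine inserts into electron-rich, ortho-substituted aryl bromides and the neutral zinc enolate leaves the benzyl ethers alone.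

Step 9
Reactants: 11 ethyl 2-[2,5-bis(benzyloxy)-3,4-dimethoxyphenyl]acetate
Product: 12 2-[2,5-bis(benzyloxy)-3,4-dimethoxyphenyl]acetic acid
Conditions: LiOH, THF/MeOH/H2O, rt; then 1 M HCl
Reagents that add atoms: lithium hydroxide, [Li+].[OH-]
Why: Saponification of an unhindered ethyl ester touches none of the aryl ethers.

Step 10
Reactants: 12 2-[2,5-bis(benzyloxy)-3,4-dimethoxyphenyl]acetic acid, 13 (S)-4-benzyl-2-oxazolidinone
Product: 15 (4S)-4-benzyl-3-{2-[2,5-bis(benzyloxy)-3,4-dimethoxyphenyl]acetyl}-1,3-oxazolidin-2-one, via mixed pivalic anhydride 14 (not isolated)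
Conditions: PivCl, Et3N, THF, −20 °C; then LiCl, 13, −20 °C to rt
Reagents that add atoms: pivaloyl chloride, CC(C)(C)C(=O)Cl (its atoms are held by 14 only)
Why: In this mixed-anhydride N-acylation of an oxazolidinone assisted by LiCl, the bulky pivaloyl side steers attack to the arylacetyl carbonyl.

Step 11
Reactants: 15 (4S)-4-benzyl-3-{2-[2,5-bis(benzyloxy)-3,4-dimethoxyphenyl]acetyl}-1,3-oxazolidin-2-one, 5 3-(benzyloxy)-4-(bromomethyl)-2-methoxyphenyl 4-methylbenzenesulfonate
Product: 17 (4S)-4-benzyl-3-{(2S)-3-[2-(benzyloxy)-3-methoxy-4-(tosyloxy)phenyl]-2-[2,5-bis(benzyloxy)-3,4-dimethoxyphenyl]propanoyl}-1,3-oxazolidin-2-one, via sodium Z-enolate 16 (not isolated)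
Conditions: NaN(SiMe3)2 (1.05 equiv), THF, −78 °C; then 5, −78 to −30 °C
Reagents that add atoms: sodium bis(trimethylsilyl)amide, C[Si](C)(C)[N-][Si](C)(C)C.[Na+] (its sodium is held by 16 only)
Why: In the Evans alkylation the sodium-chelated Z-enolate is shielded on one face by the benzyl group of the (S)-auxiliary, so the bromide should enter from the open face and set the future C3 as S.

Step 12
Reactants: 17 (4S)-4-benzyl-3-{(2S)-3-[2-(benzyloxy)-3-methoxy-4-(tosyloxy)phenyl]-2-[2,5-bis(benzyloxy)-3,4-dimethoxyphenyl]propanoyl}-1,3-oxazolidin-2-one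
Product: 18 3-(benzyloxy)-4-{(2S)-2-[2,5-bis(benzyloxy)-3,4-dimethoxyphenyl]-3-hydroxypropyl}-2-methoxyphenyl 4-methylbenzenesulfonate
Conditions: LiBH4, THF/Et2O, 0 °C to rt
Reagents that add atoms: none
Why: In this reductive cleavage of an N-acyl oxazolidinone, hydride attacks the exocyclic carbonyl under non-enolising conditions, so the α-aryl centre should keep its configuration and the tosylate survives.

Step 13
Reactants: 18 3-(benzyloxy)-4-{(2S)-2-[2,5-bis(benzyloxy)-3,4-dimethoxyphenyl]-3-hydroxypropyl}-2-methoxyphenyl 4-methylbenzenesulfonate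
Product: 19 3-(benzyloxy)-4-{(2S)-2-[2,5-bis(benzyloxy)-3,4-dimethoxyphenyl]-3-hydroxypropyl}-2-methoxyphenol
Conditions: Mg turnings, MeOH/THF, rt; then aq HCl
Reagents that add atoms: none
Why: In this dissolving-metal desulfonylation, electron transfer from magnesium to the arenesulfonyl group cleaves the S–O bond at room temperature and leaves benzyl ethers, methyl ethers and the non-acidic C–H stereocentre alone.

Step 14
Reactants: 19 3-(benzyloxy)-4-{(2S)-2-[2,5-bis(benzyloxy)-3,4-dimethoxyphenyl]-3-hydroxypropyl}-2-methoxyphenol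
Product: 21 (3S)-8-(benzyloxy)-3-[2,5-bis(benzyloxy)-3,4-dimethoxyphenyl]-7-methoxychroman-6-ol, via spirodienone 20 (not isolated)
Conditions: PhI(OAc)2 (1.0 equiv), CH2Cl2/(CF3)2CHOH 4:1, 0.02 M, −20 to 0 °C; evaporate with toluene; BF3·OEt2, CH2Cl2, −40 to 0 °C
Reagents that add atoms: none
Why: The phenol exchanges an acetate on trivalent iodine and, as PhI departs, the electron-poor ring is captured at the carbon para to oxygen (future C8a) by the side-chain hydroxyl in a 5-exo-trig closure that makes O1–C8a and spirodienone 20. BF3 on the dienone carbonyl then sets off a dienone-phenol rearrangement in which C4 moves from the spiro carbon to the adjacent CH (future C4a), the charge left behind being carried by O1 as an oxocarbenium ion, and proton loss rearomatises, so the six-membered ring arises by 1,2-shift ring expansion of the tetrahydrofuran and the former phenol oxygen ends up on C6. The closest known reaction types are the PhI(OAc)2 spiroetherification of 4-(3-hydroxypropyl)phenols and the acid-promoted rearrangement of 1-oxaspiro[4.5]deca-6,9-dien-8-ones to chroman-6-ols. The spiro carbon is a transient, uncontrolled stereocentre that is erased on rearomatisation, no lasting stereocentre is formed, and C3 takes no part. Chemoselectivity in the oxidation rests on the phenol being the only group able to bind iodine, on the short tether of the primary alcohol, and on high dilution in a non-nucleophilic fluoroalcohol mixture with exactly one equivalent of oxidant, which together should keep ring B carbon, solvent and product 21 out of play. Regioselectivity in the shift rests on the substrate: carbon migration leaves an oxygen-stabilised cation whereas oxygen migration would not, and of the two neighbours only the unsubstituted one can lose a proton, a shift to the benzyloxy-bearing carbon being reversible and unproductive.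

Step 15
Reactants: 21 (3S)-8-(benzyloxy)-3-[2,5-bis(benzyloxy)-3,4-dimethoxyphenyl]-7-methoxychroman-6-ol
Product: 22 (3S)-8-(benzyloxy)-3-[2,5-bis(benzyloxy)-3,4-dimethoxyphenyl]-6,7-dimethoxychroman
Conditions: MeI, K2CO3, acetone, reflux
Reagents that add atoms: iodomethane, CI
Why: Williamson methylation acts on the only free hydroxyl in the molecule.

Step 16
Reactants: 22 (3S)-8-(benzyloxy)-3-[2,5-bis(benzyloxy)-3,4-dimethoxyphenyl]-6,7-dimethoxychroman
Product: 24 2,3-dimethoxy-5-[(3S)-8-hydroxy-6,7-dimethoxychroman-3-yl]-1,4-benzoquinone, via hydroquinone 23 (not isolated)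
Conditions: H2 (1 atm), 10% Pd/C, EtOAc, rt; filter under Ar; Ag2O (1.05 equiv), rt
Reagents that add atoms: none
Why: Catalytic hydrogenolysis should remove all three benzyl ethers without touching the chroman, and a near-stoichiometric charge of Ag2O under neutral conditions should oxidise the far more easily oxidised ring B hydroquinone while the ring A phenol and C3 stay as they are.

**Compound list**
1 | 2,4-dihydroxy-3-methoxybenzaldehyde | COc1c(O)ccc(C=O)c1O | starting material
2 | 4-formyl-3-hydroxy-2-methoxyphenyl 4-methylbenzenesulfonate | COc1c(OS(=O)(=O)c2ccc(C)cc2)ccc(C=O)c1O | intermediate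
3 | 3-(benzyloxy)-4-formyl-2-methoxyphenyl 4-methylbenzenesulfonate | COc1c(OS(=O)(=O)c2ccc(C)cc2)ccc(C=O)c1OCc3ccccc3 | intermediate
4 | 3-(benzyloxy)-4-(hydroxymethyl)-2-methoxyphenyl 4-methylbenzenesulfonate | COc1c(OS(=O)(=O)c2ccc(C)cc2)ccc(CO)c1OCc3ccccc3 | intermediate
5 | 3-(benzyloxy)-4-(bromomethyl)-2-methoxyphenyl 4-methylbenzenesulfonate | COc1c(OS(=O)(=O)c2ccc(C)cc2)ccc(CBr)c1OCc3ccccc3 | intermediate
6 | 2,3-dimethoxyphenol | COc1cccc(O)c1OC | starting material
7 | 2,3-dimethoxy-1,4-benzoquinone | COC1=C(OC)C(=O)C=CC1=O | intermediate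
8 | 2,3-dimethoxybenzene-1,4-diol (not isolated) | COc1c(O)ccc(O)c1OC | intermediate
9 | 1,4-bis(benzyloxy)-2,3-dimethoxybenzene | COc1c(OCc2ccccc2)ccc(OCc3ccccc3)c1OC | intermediate
10 | 1,4-bis(benzyloxy)-5-bromo-2,3-dimethoxybenzene | COc1c(OCc2ccccc2)cc(Br)c(OCc3ccccc3)c1OC | intermediate
11 | ethyl 2-[2,5-bis(benzyloxy)-3,4-dimethoxyphenyl]acetate | CCOC(=O)Cc1cc(OCc2ccccc2)c(OC)c(OC)c1OCc3ccccc3 | intermediate
12 | 2-[2,5-bis(benzyloxy)-3,4-dimethoxyphenyl]acetic acid | OC(=O)Cc1cc(OCc2ccccc2)c(OC)c(OC)c1OCc3ccccc3 | intermediate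
13 | (S)-4-benzyl-2-oxazolidinone | O=C1N[C@@H](Cc2ccccc2)CO1 | starting material
14 | 2-[2,5-bis(benzyloxy)-3,4-dimethoxyphenyl]acetic pivalic anhydride (not isolated) | CC(C)(C)C(=O)OC(=O)Cc1cc(OCc2ccccc2)c(OC)c(OC)c1OCc3ccccc3 | intermediate
15 | (4S)-4-benzyl-3-{2-[2,5-bis(benzyloxy)-3,4-dimethoxyphenyl]acetyl}-1,3-oxazolidin-2-one | O=C1OC[C@H](Cc2ccccc2)N1C(=O)Cc3cc(OCc4ccccc4)c(OC)c(OC)c3OCc5ccccc5 | intermediate
16 | sodium Z-enolate of 15 (not isolated) | [Na+].[O-]/C(=C\c1cc(OCc2ccccc2)c(OC)c(OC)c1OCc3ccccc3)N4[C@@H](Cc5ccccc5)COC4=O | intermediate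
17 | (4S)-4-benzyl-3-{(2S)-3-[2-(benzyloxy)-3-methoxy-4-(tosyloxy)phenyl]-2-[2,5-bis(benzyloxy)-3,4-dimethoxyphenyl]propanoyl}-1,3-oxazolidin-2-one | O=C1OC[C@H](Cc2ccccc2)N1C(=O)[C@@H](Cc3ccc(OS(=O)(=O)c4ccc(C)cc4)c(OC)c3OCc5ccccc5)c6cc(OCc7ccccc7)c(OC)c(OC)c6OCc8ccccc8 | intermediate
18 | 3-(benzyloxy)-4-{(2S)-2-[2,5-bis(benzyloxy)-3,4-dimethoxyphenyl]-3-hydroxypropyl}-2-methoxyphenyl 4-methylbenzenesulfonate | OC[C@@H](Cc1ccc(OS(=O)(=O)c2ccc(C)cc2)c(OC)c1OCc3ccccc3)c4cc(OCc5ccccc5)c(OC)c(OC)c4OCc6ccccc6 | intermediate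
19 | 3-(benzyloxy)-4-{(2S)-2-[2,5-bis(benzyloxy)-3,4-dimethoxyphenyl]-3-hydroxypropyl}-2-methoxyphenol | OC[C@@H](Cc1ccc(O)c(OC)c1OCc2ccccc2)c3cc(OCc4ccccc4)c(OC)c(OC)c3OCc5ccccc5 | intermediate
20 | (3S)-6-(benzyloxy)-3-[2,5-bis(benzyloxy)-3,4-dimethoxyphenyl]-7-methoxy-1-oxaspiro[4.5]deca-6,9-dien-8-one, both configurations at the spiro carbon (not isolated) | O=C1C=CC2(C[C@H](CO2)c3cc(OCc4ccccc4)c(OC)c(OC)c3OCc5ccccc5)C(OCc6ccccc6)=C1OC | intermediate
21 | (3S)-8-(benzyloxy)-3-[2,5-bis(benzyloxy)-3,4-dimethoxyphenyl]-7-methoxychroman-6-ol | COc1c(OC)c(OCc2ccccc2)cc([C@H]3COc4c(cc(O)c(OC)c4OCc5ccccc5)C3)c1OCc6ccccc6 | intermediate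
22 | (3S)-8-(benzyloxy)-3-[2,5-bis(benzyloxy)-3,4-dimethoxyphenyl]-6,7-dimethoxychroman | COc1c(OC)c(OCc2ccccc2)cc([C@H]3COc4c(cc(OC)c(OC)c4OCc5ccccc5)C3)c1OCc6ccccc6 | intermediate
23 | 2,3-dimethoxy-5-[(3S)-8-hydroxy-6,7-dimethoxychroman-3-yl]benzene-1,4-diol (not isolated) | COc1c(OC)c(O)cc([C@H]3COc4c(cc(OC)c(OC)c4O)C3)c1O | intermediate
24 | 2,3-dimethoxy-5-[(3S)-8-hydroxy-6,7-dimethoxychroman-3-yl]-1,4-benzoquinone (CNP0269725.1) | COC1=C(OC)C(=O)C([C@H]2COc3c(cc(OC)c(OC)c3O)C2)=CC1=O | target

Total step count: 16.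
Longest linear sequence: 12 steps (steps 5 to 16, from 6 to 24). Steps 1 to 4 form the four-step ring A branch that enters at step 11.

**Steps most likely to fail**

Step 14.
- Risks:
  - Oxidised ring A may be captured by the free carbon of ring B instead of the hydroxyl.
  - The tetraalkoxy ring B may transfer an electron to the iodane.
  - The benzyl group may be lost from the vinylogous ester oxygen once BF3 is bound.
  - Oxygen may migrate instead of carbon.
  - The product phenol may be over-oxidised by leftover oxidant.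
- Fallback: O1–C8a is made by metal-catalysed aryl etherification instead of dearomatisation. It sets out from 15 and comes back at 22.
  - Commercial 3-hydroxy-4,5-dimethoxybenzaldehyde is brominated ortho to the phenol (NBS, cat. i-Pr2NH, CH2Cl2) to 2-bromo-3-hydroxy-4,5-dimethoxybenzaldehyde F1.
  - F1 is benzylated (BnBr, K2CO3, DMF) to 3-(benzyloxy)-2-bromo-4,5-dimethoxybenzaldehyde F2, which is reduced (NaBH4) to [3-(benzyloxy)-2-bromo-4,5-dimethoxyphenyl]methanol F3.
  - F3 is converted with PBr3 into 3-(benzyloxy)-2-bromo-1-(bromomethyl)-4,5-dimethoxybenzene F4.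
  - Enolate 16, generated from 15 as in step 11, is alkylated with F4 to the (2S)-configured bromoaryl imide F5, and LiBH4 gives the (2S)-configured bromoaryl propanol F6.
  - An intramolecular Buchwald–Hartwig C–O coupling (Pd(OAc)2, a bulky di-tert-butyl biaryl phosphine, Cs2CO3, toluene, 80 °C) then closes the chroman to 22, which already carries the 6-OMe group.

Step 11.
- Risks: a hindered enolate may be alkylated only slowly by an ortho-substituted bromide, facial selectivity may erode, or surplus base may epimerise the acidic α-aryl position.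
- Fallback: the auxiliary is replaced by catalytic asymmetric hydrogenation. It sets out from 12 and 3 and comes back at 18.
  - A Perkin condensation of 12 with 3 (Ac2O, Et3N, 110 °C) gives the (E)-2,3-diarylacrylic acid F7.
  - F7 is hydrogenated with a cationic iridium catalyst [Ir(cod)(P,N)]B[3,5-(CF3)2C6H3]4 bearing a chiral spiro phosphine-oxazoline ligand. The ligand antipode is chosen to deliver the (S)-2,3-diarylpropanoic acid F8, and the benzyl ethers are inert to the homogeneous catalyst.
  - BH3·THF then reduces the acid to 18.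

Step 8.
- Risks: oxidative addition into the electron-rich, ortho-substituted bromide may be sluggish, the zinc enolate may be protonated, or it may self-condense.
- Fallback: the two-carbon acid side chain is built by organolithium chemistry. It sets out from 10 and comes back at 12, so step 9 is also bypassed.
  - Bromine–lithium exchange (n-BuLi, THF, −78 °C) gives [2,5-bis(benzyloxy)-3,4-dimethoxyphenyl]lithium F9.
  - Oxirane with BF3·OEt2 at −78 °C gives 2-[2,5-bis(benzyloxy)-3,4-dimethoxyphenyl]ethanol F10.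
  - TEMPO (cat.), NaClO2 and NaOCl (cat.) in MeCN/phosphate buffer oxidise the alcohol to 12.

**Further compounds**
F1 | step 14 | 2-bromo-3-hydroxy-4,5-dimethoxybenzaldehyde | COc1cc(C=O)c(Br)c(O)c1OC
F2 | step 14 | 3-(benzyloxy)-2-bromo-4,5-dimethoxybenzaldehyde | COc1cc(C=O)c(Br)c(OCc2ccccc2)c1OC
F3 | step 14 | [3-(benzyloxy)-2-bromo-4,5-dimethoxyphenyl]methanol | COc1cc(CO)c(Br)c(OCc2ccccc2)c1OC
F4 | step 14 | 3-(benzyloxy)-2-bromo-1-(bromomethyl)-4,5-dimethoxybenzene | COc1cc(CBr)c(Br)c(OCc2ccccc2)c1OC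
F5 | step 14 | (4S)-4-benzyl-3-{(2S)-3-[3-(benzyloxy)-2-bromo-4,5-dimethoxyphenyl]-2-[2,5-bis(benzyloxy)-3,4-dimethoxyphenyl]propanoyl}-1,3-oxazolidin-2-one | O=C1OC[C@H](Cc2ccccc2)N1C(=O)[C@@H](Cc3cc(OC)c(OC)c(OCc4ccccc4)c3Br)c5cc(OCc6ccccc6)c(OC)c(OC)c5OCc7ccccc7
F6 | step 14 | (2S)-3-[3-(benzyloxy)-2-bromo-4,5-dimethoxyphenyl]-2-[2,5-bis(benzyloxy)-3,4-dimethoxyphenyl]propan-1-ol | OC[C@@H](Cc1cc(OC)c(OC)c(OCc2ccccc2)c1Br)c3cc(OCc4ccccc4)c(OC)c(OC)c3OCc5ccccc5
F7 | step 11 | (E)-3-[2-(benzyloxy)-3-methoxy-4-(tosyloxy)phenyl]-2-[2,5-bis(benzyloxy)-3,4-dimethoxyphenyl]acrylic acid | OC(=O)/C(=C/c1ccc(OS(=O)(=O)c2ccc(C)cc2)c(OC)c1OCc3ccccc3)c4cc(OCc5ccccc5)c(OC)c(OC)c4OCc6ccccc6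
F8 | step 11 | (2S)-3-[2-(benzyloxy)-3-methoxy-4-(tosyloxy)phenyl]-2-[2,5-bis(benzyloxy)-3,4-dimethoxyphenyl]propanoic acid | OC(=O)[C@@H](Cc1ccc(OS(=O)(=O)c2ccc(C)cc2)c(OC)c1OCc3ccccc3)c4cc(OCc5ccccc5)c(OC)c(OC)c4OCc6ccccc6
F9 | step 8 | [2,5-bis(benzyloxy)-3,4-dimethoxyphenyl]lithium | [Li]c1cc(OCc2ccccc2)c(OC)c(OC)c1OCc3ccccc3
F10 | step 8 | 2-[2,5-bis(benzyloxy)-3,4-dimethoxyphenyl]ethanol | OCCc1cc(OCc2ccccc2)c(OC)c(OC)c1OCc3ccccc3
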